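Cuts: (a) the ester between C13–O of unit B and the central carboxyl of isocitrate A; (b) in each half the ether bond C11–O, made while C11 is still allylic; (c) in each drimane C9–C10; (d) in unit B C4–C5 (epoxide-opened polyene closure); (e) in unit A the bond C4–C5 is returned to C4–C10.
Enabling feature: in ring A of unit A (C1–C2–C3–C4–C5–C10) the gem-dimethyl carbon C4, the methine C5 and the methyl-bearing quaternary C10 stand in a row. A 1,2-shift of C4 from C10 to C5 therefore derives ring A from the 1,2,2-trimethylcyclopentane ring (C1–C2–C3–C4–C10) of camphoric acid, with C5 as exocyclic carbinyl carbon, and leaves the cation on C10, where ring B must close.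
Forward, unit A: camphoric acid → methyl ketone → C6–C7 propargylation → C5 carbinol → Z-iodoalkene → ether with isocitrate A → allylsilane → mesylate. One solvolysis then enlarges the five-membered ring to ring A, closes ring B and installs the C8=C12 methylene.
Forward, unit B and union: geranyl bromide → the same iodoalkene/ether/allylsilane sequence with isocitrate B, terminal allylic oxidation, epoxidation, chair–chair bicyclisation (rings A and B together), C3 deoxygenation. The halves are esterified and the two tert-butyl esters are removed last.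
Stereochemistry: C2' comes from D-malic acid or dimethyl D-malate and C3' from Fráter–Seebach alkylation. In unit A, C10 comes from (1S,3R)-camphoric acid and C5 from a CBS reduction (both inverted in the key step), and C9 from the alkene geometry. In unit B, C4, C5, C9 and C10 come from a Sharpless epoxidation relayed through the chair–chair closure.

Key step: step 15

Remark: drimane numbering is used for both sesquiterpene units (C11 = CH2O on C9; C12 = exocyclic CH2; C13 = 4α-CH2O of unit B; albicanyl = drim-8(12)-en-11-yl). Isocitrate carbons carry primes (C2' ether carbon; C3' central methine). Unit A is the gem-dimethyl drimane and unit B the 13-oxygenated one. D-malic acid, dimethyl D-malate, (1S,3R)-camphoric acid and geranyl bromide are assumed to be catalogue items.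

Step 1
Reactants: 1 D-malic acid
Product: 3 (R)-malic acid 1-methyl ester, via O-trifluoroacetyl-D-malic anhydride 2 (not isolated)
Conditions: (CF3CO)2O, 0 °C to rt, evaporate; MeOH, rt
Reagents that add atoms: methanol (SMILES: CO)
Why: Anhydride formation and regioselective alcoholysis: the cyclic anhydride should open at the carbonyl next to the electron-withdrawing trifluoroacetoxy group and the trifluoroacetate is then lost to methanol, so only the carboxyl on C2' is esterified and the (R) centre is untouched.

Step 2
Reactants: 3 (R)-malic acid 1-methyl ester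
Product: 4 1-methyl 4-[2-(trimethylsilyl)ethyl] (R)-malate
Conditions: Me3SiCH2CH2OH (3 equiv), EDC·HCl, DMAP (cat), CH2Cl2, 0 °C to rt
Reagents that add atoms: 2-(trimethylsilyl)ethanol (SMILES: C[Si](C)(C)CCO)
Why: Steglich-type carbodiimide esterification should take the only free carboxyl group, the excess primary alcohol outrunning the deactivated secondary hydroxyl of the substrate.

Step 3
Reactants: 4 1-methyl 4-[2-(trimethylsilyl)ethyl] (R)-malate
Product: 6 isocitrate block A, via dilithio alkoxide enolate 5 (not isolated)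
Conditions: LiN(SiMe3)2 (2.2 equiv), THF, −78 to −20 °C; BrCH2CO2t-Bu, −78 °C; AcOH quench at −78 °C
Reagents that add atoms: tert-butyl bromoacetate (SMILES: CC(C)(C)OC(=O)CBr)
Why: Fráter–Seebach alkylation: the chelated alkoxide enolate is alkylated on the face anti to the ester substituent on C2', which sets C3' as (S) in the anti (natural threo) series, and the tert-butyl ester resists lactonisation by the neighbouring alkoxide.

Step 4
Reactants: 7 dimethyl D-malate
Product: 9 isocitrate block B, via dilithio alkoxide enolate 8 (not isolated)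
Conditions: LiN(SiMe3)2 (2.2 equiv), THF, −78 to −20 °C; BrCH2CO2t-Bu, −78 °C; AcOH quench at −78 °C
Reagents that add atoms: tert-butyl bromoacetate (SMILES: CC(C)(C)OC(=O)CBr)
Why: The same Fráter–Seebach alkylation sets C3' as (S) anti to the C2' oxygen and delivers the terminal carboxyl as the only tert-butyl ester.

Step 5
Reactants: 10 (1S,3R)-(−)-camphoric acid
Product: 13 (S)-camphonanic acid, via camphoric anhydride 11 (not isolated), via Barton ester 12 (not isolated)
Conditions: DCC (1.0 equiv), CH2Cl2, 0 °C; 1-hydroxypyridine-2(1H)-thione, DMAP (cat), dark, rt; t-BuSH, hν (tungsten lamp), rt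
Reagents that add atoms: none
Why: Barton reductive decarboxylation: only the secondary carbonyl is open to the thiohydroxamic acid because the tertiary one lies between two quaternary carbons, photolysis drains the ester irreversibly, and the quaternary (S) centre, the later C10, is not touched.

Step 6
Reactants: 13 (S)-camphonanic acid
Product: 14 1-[(1S)-1,2,2-trimethylcyclopentyl]ethan-1-one
Conditions: MeLi (2.5 equiv), Et2O, 0 °C to rt; poured into cold aq HCl
Reagents that add atoms: methyllithium (SMILES: [Li]C)
Why: Addition of an alkyllithium to a lithium carboxylate is a standard ketone synthesis that suits hindered acids, because the carboxylate takes up only one equivalent of reagent before work-up.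

Step 7
Reactants: 14 1-[(1S)-1,2,2-trimethylcyclopentyl]ethan-1-one
Product: 16 1-[(1S)-1,2,2-trimethylcyclopentyl]pent-4-yn-1-one, via lithium enolate 15 (not isolated)
Conditions: LiN(iPr)2, THF, −78 °C; HC≡CCH2Br, −78 to −20 °C
Reagents that add atoms: propargyl bromide (SMILES: C#CCBr)
Why: Kinetic enolate alkylation: the ketone can enolise only toward its methyl group and the reactive propargylic bromide forms the C6–C7 bond at low temperature.

Step 8
Reactants: 16 1-[(1S)-1,2,2-trimethylcyclopentyl]pent-4-yn-1-one
Product: 17 (1S)-1-[(1S)-1,2,2-trimethylcyclopentyl]pent-4-yn-1-ol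
Conditions: (R)-2-methyl-CBS-oxazaborolidine (0.2 equiv), BH3·SMe2 (0.7 equiv), THF, −20 °C, slow addition of 16; MeOH
Reagents that add atoms: none
Why: Corey–Bakshi–Shibata reduction: the catalyst tells the tertiary alkyl group from the unbranched chain as it does in pinacolone, the (R)-catalyst giving the (5S)-carbinol under reagent control, and the catalysed carbonyl reduction outruns hydroboration of the alkyne.

Step 9
Reactants: 17 (1S)-1-[(1S)-1,2,2-trimethylcyclopentyl]pent-4-yn-1-ol
Product: 19 (6S)-6-[(1S)-1,2,2-trimethylcyclopentyl]hex-2-yne-1,6-diol, via dilithio alkoxide acetylide 18 (not isolated)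
Conditions: n-BuLi (2.2 equiv), THF, −78 °C; (CH2O)n, −78 °C to rt; H2O
Reagents that add atoms: paraformaldehyde, counted as formaldehyde (SMILES: C=O)
Why: Hydroxymethylation of a lithium acetylide by formaldehyde is a standard one-carbon homologation (it adds C11), and the hindered lithium alkoxide at C5 is a spectator.

Step 10
Reactants: 19 (6S)-6-[(1S)-1,2,2-trimethylcyclopentyl]hex-2-yne-1,6-diol
Product: 21 (2Z,6S)-3-iodo-6-[(1S)-1,2,2-trimethylcyclopentyl]hex-2-ene-1,6-diol, via cyclic alkenylaluminate 20 (not isolated)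
Conditions: NaAlH2(OCH2CH2OMe)2 (3.5 equiv), THF, 0 °C to rt; I2, THF, −78 °C
Reagents that add atoms: iodine (SMILES: II)
Why: Hydroxyl-directed trans-hydroalumination of the propargylic alcohol places aluminium on C8 in a five-membered chelate and iodinolysis keeps the geometry, so iodine ends cis to C11 and C7 trans to C11.

Step 11
Reactants: 21 (2Z,6S)-3-iodo-6-[(1S)-1,2,2-trimethylcyclopentyl]hex-2-ene-1,6-diol
Product: 22 (1S,4Z)-6-bromo-4-iodo-1-[(1S)-1,2,2-trimethylcyclopentyl]hex-4-en-1-ol
Conditions: NBS and Me2S premixed, CH2Cl2, −30 to 0 °C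
Reagents that add atoms: N-bromosuccinimide (SMILES: O=C1CCC(=O)N1Br)
Why: Corey–Kim-type halogenation with the preformed bromosulfonium salt converts allylic alcohols selectively, the neopentylic C5 hydroxyl is returned unchanged on work-up, and it cannot close onto C11 because C7 and C11 are trans on the alkene.

Step 12
Reactants: 22 (1S,4Z)-6-bromo-4-iodo-1-[(1S)-1,2,2-trimethylcyclopentyl]hex-4-en-1-ol; 6 isocitrate block A
Product: 23 iodoalkenyl ether A
Conditions: Ag2O (2 equiv), 6 (1.5 equiv), 4 Å molecular sieves, CH2Cl2, dark, rt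
Reagents that add atoms: none
Why: Ag2O-mediated O-alkylation (Purdie-type Williamson etherification) joins C11 to the C2' oxygen under essentially neutral conditions, which spares C2', C3' and the three esters, and the crowded C5 hydroxyl does not compete.

Step 13
Reactants: 23 iodoalkenyl ether A
Product: 24 allylsilane carbinol A
Conditions: Me3SiCH2MgCl and ZnCl2, THF, 0 °C; Pd(PPh3)4 (5 mol %), rt
Reagents that add atoms: (trimethylsilyl)methylmagnesium chloride (SMILES: C[Si](C)(C)C[Mg]Cl)
Why: Negishi coupling: zerovalent palladium inserts into the C–I bond with retention and the ester-tolerant zinc reagent delivers the CH2SiMe3 group, giving the allylsilane with C12 cis to C11.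

Step 14
Reactants: 24 allylsilane carbinol A
Product: 25 allylsilane mesylate A
Conditions: MsCl, Et3N, CH2Cl2, −30 to 0 °C, cold work-up, used at once
Reagents that add atoms: methanesulfonyl chloride (SMILES: CS(=O)(=O)Cl)
Why: Sulfonylation through sulfene reaches even the crowded C5 hydroxyl without touching the C–O bond, so the (5S) configuration is kept.

Step 15
Reactants: 25 allylsilane mesylate A
Product: 27 albicanyl ether A, via ring-enlarged C10 cation 26 (not isolated)
Conditions: (CF3)2CHOH, 2,6-lutidine (2 equiv), 0.005 M, rt to 45 °C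
Reagents that add atoms: none
Why: Proposed new method: ionisation of the neopentylic C5 mesylate in the strongly ionising, non-nucleophilic solvent is assisted by the antiperiplanar C10–C4 bond, so that C4 migrates from C10 to C5 (Wagner–Meerwein shift), the cyclopentane C1–C2–C3–C4–C10 becomes six-membered ring A with a tertiary cation at C10, C9 of the tethered allylsilane captures this cation and loss of the silyl group from C12 leaves the C8=C12 methylene. The closest known reaction types are the solvolytic cyclopentylcarbinyl-to-cyclohexyl ring enlargement (as in the D-homoannulation of pregnan-20-yl sulfonates), the allylsilane-terminated cation–olefin cyclisation and the enlargement-then-annulation sequence of triterpene biosynthesis, but their union in one event on such a substrate has not been shown. Ring A arises by one-carbon ring expansion through the 1,2-alkyl shift and ring B closes in the 6-endo-trig mode (C9 onto C10) through a chair-like transition state. C5 is set by inversion of the (5S)-carbinol carbon because C4 enters anti to the leaving group, C10 is set because C9 enters anti to the departing C4, the (10S) configuration from camphoric acid having been chosen so that this anti attack and the equatorial-chain chair closure of a relaxed cation both give the trans-decalin, and C9 follows from the alkene geometry, C11 being trans to C7 and hence equatorial. The step needs migration of C4 rather than of C1 or the methyl group, which the higher migratory aptitude of the fully substituted carbon, the relief of the vicinal quaternary strain and the gain of a six-membered ring should secure, and it needs capture of the cation ahead of proton loss or hydride shift, which the nucleophilic allylsilane in a six-membered transition state and the lutidine buffer should secure. The esters and the allylic ether are weak donors and poor leaving groups under these buffered conditions and should remain spectators.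

Step 16
Reactants: 27 albicanyl ether A
Product: 28 acid A
Conditions: Bu4NF (2 equiv), THF, 0 °C to rt; cold dilute aq HCl
Reagents that add atoms: none
Why: Fluoride-induced fragmentation of the 2-(trimethylsilyl)ethyl ester frees only the central carboxyl and leaves the methyl and tert-butyl esters and the exocyclic alkene alone.

Step 17
Reactants: 29 geranyl bromide
Product: 31 (6E)-7,11-dimethyldodeca-6,10-dien-2-yn-1-ol, via lithium acetylide 30 (not isolated)
Conditions: propyne, n-BuLi (2 equiv), TMEDA, THF–hexane, −78 to 0 °C; 29, −78 to 0 °C; (CH2O)n, rt; H2O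
Reagents that add atoms: propyne (SMILES: CC#C); paraformaldehyde, counted as formaldehyde (SMILES: C=O)
Why: Propargylation of the allylic bromide by 1,3-dilithiopropyne occurs at the more reactive sp3 carbanion by direct displacement (C6–C7 bond), and the remaining acetylide is hydroxymethylated in the same flask.

Step 18
Reactants: 31 (6E)-7,11-dimethyldodeca-6,10-dien-2-yn-1-ol
Product: 33 (2Z,6E)-3-iodo-7,11-dimethyldodeca-2,6,10-trien-1-ol, via cyclic alkenylaluminate 32 (not isolated)
Conditions: NaAlH2(OCH2CH2OMe)2 (2 equiv), THF, 0 °C to rt; I2, THF, −78 °C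
Reagents that add atoms: iodine (SMILES: II)
Why: Hydroxyl-directed trans-hydroalumination and iodinolysis with retention put iodine on C8 cis to C11, as in step 10.

Step 19
Reactants: 33 (2Z,6E)-3-iodo-7,11-dimethyldodeca-2,6,10-trien-1-ol
Product: 34 (2Z,6E)-1-bromo-3-iodo-7,11-dimethyldodeca-2,6,10-triene
Conditions: NBS and Me2S premixed, CH2Cl2, −30 to 0 °C
Reagents that add atoms: N-bromosuccinimide (SMILES: O=C1CCC(=O)N1Br)
Why: Corey–Kim-type halogenation with the preformed bromosulfonium salt replaces the allylic hydroxyl without allylic transposition and leaves no free brominating agent for the trisubstituted alkenes.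

Step 20
Reactants: 34 (2Z,6E)-1-bromo-3-iodo-7,11-dimethyldodeca-2,6,10-triene; 9 isocitrate block B
Product: 35 iodotrienyl ether B
Conditions: Ag2O (2 equiv), 9 (1.5 equiv), 4 Å molecular sieves, CH2Cl2, dark, rt
Reagents that add atoms: none
Why: The same Ag2O-mediated O-alkylation forms the C11–O–C2' ether under neutral conditions with retention at C2' and C3'.

Step 21
Reactants: 35 iodotrienyl ether B
Product: 36 12-hydroxy iodotrienyl ether B
Conditions: SeO2 (0.2 equiv), t-BuOOH, CH2Cl2, 0 °C to rt
Reagents that add atoms: tert-butyl hydroperoxide (SMILES: CC(C)(C)OO)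
Why: Selenium dioxide allylic oxidation (ene reaction then 2,3-sigmatropic shift) attacks the most electron-rich and least hindered terminal trisubstituted alkene and gives the E-allylic alcohol, the iodoalkene being deactivated.

Step 22
Reactants: 36 12-hydroxy iodotrienyl ether B
Product: 37 allylsilane allylic alcohol B
Conditions: Me3SiCH2MgCl and ZnCl2, THF, 0 °C; Pd(PPh3)4 (5 mol %), rt
Reagents that add atoms: (trimethylsilyl)methylmagnesium chloride (SMILES: C[Si](C)(C)C[Mg]Cl)
Why: Negishi coupling with retention of the alkene geometry installs the allylsilane after the selenium step, which an allylsilane would not survive, and tolerates the esters and the free hydroxyl.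

Step 23
Reactants: 37 allylsilane allylic alcohol B
Product: 38 epoxy alcohol B
Conditions: Ti(OiPr)4 (0.15 equiv), L-(+)-diethyl tartrate (0.2 equiv), t-BuOOH, 4 Å molecular sieves, CH2Cl2, −20 °C
Reagents that add atoms: tert-butyl hydroperoxide (SMILES: CC(C)(C)OO)
Why: Sharpless asymmetric epoxidation acts only on the alkene that carries the free allylic hydroxyl, and L-(+)-diethyl tartrate should give the (3S,4S)-epoxide as with other E-2-methylalk-2-en-1-ols.

Step 24
Reactants: 38 epoxy alcohol B
Product: 39 silyl-protected epoxide B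
Conditions: t-BuPh2SiCl, imidazole, CH2Cl2, 0 °C to rt
Reagents that add atoms: tert-butyl(chloro)diphenylsilane (SMILES: CC(C)(C)[Si](Cl)(c1ccccc1)c1ccccc1)
Why: Silylation of the primary alcohol under weakly basic conditions avoids epoxide migration, and the bulky weakly basic silyl ether keeps the C13 oxygen from chelating the Lewis acid in the next step.

Step 25
Reactants: 39 silyl-protected epoxide B
Product: 40 3β-hydroxy bicycle B
Conditions: MeAlCl2 (5 equiv), CH2Cl2, −78 °C, short contact; Et3N–MeOH quench, then H2O
Reagents that add atoms: none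
Why: Epoxide-initiated cation–olefin bicyclisation terminated by an allylsilane: chair–chair folding with anti opening at C4 turns the E-CH2O group into the equatorial 4α substituent, relays the epoxide configuration to C5, C10 and C9 (trans-decalin with equatorial C11), and loss of silicon fixes the C8=C12 methylene.

Step 26
Reactants: 40 3β-hydroxy bicycle B
Product: 41 3-O-(imidazol-1-ylthiocarbonyl) bicycle B
Conditions: 1,1'-thiocarbonyldiimidazole, DMAP, toluene, 80 °C
Reagents that add atoms: 1,1'-thiocarbonyldiimidazole (SMILES: S=C(n1ccnc1)n1ccnc1)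
Why: Thioacylation of the only free hydroxyl, an equatorial secondary alcohol, is the first half of the Barton–McCombie sequence and needs no strong base.

Step 27
Reactants: 41 3-O-(imidazol-1-ylthiocarbonyl) bicycle B
Product: 42 13-silyloxyalbicanyl ether B
Conditions: Bu3SnH, AIBN (cat), toluene, 100 °C
Reagents that add atoms: none
Why: Barton–McCombie deoxygenation: the stannyl radical adds to sulfur, the C3–O bond fragments, and the secondary C3 radical, which has no alkene within cyclisation range, is reduced by the stannane.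

Step 28
Reactants: 42 13-silyloxyalbicanyl ether B
Product: 43 alcohol B
Conditions: HF·pyridine, pyridine, THF, 0 °C to rt
Reagents that add atoms: none
Why: Fluoride cleavage of the silyl ether in a weakly acidic buffer avoids base-induced elimination in the isocitrate part and leaves the tert-butyl ester and the exocyclic alkene intact.

Step 29
Reactants: 28 acid A; 43 alcohol B
Product: 44 di-tert-butyl ester of the target
Conditions: 2-methyl-6-nitrobenzoic anhydride, DMAP, Et3N, CH2Cl2, rt
Reagents that add atoms: none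
Why: Shiina esterification through the mixed anhydride with acyl transfer by DMAP suits a hindered acid and a neopentylic alcohol at room temperature, which limits epimerisation at C3'.

Step 30
Reactants: 44 di-tert-butyl ester of the target
Product: 46 CNP0139922.2, via bis(trimethylsilyl) ester 45 (not isolated)
Conditions: Me3SiOTf (6 equiv), 2,6-lutidine (9 equiv), CH2Cl2, 0 °C to rt; pH 5 aqueous buffer
Reagents that add atoms: none
Why: Silyl-triflate-mediated cleavage of tert-butyl esters under lutidine buffer proceeds by loss of isobutene without free strong acid, so the exocyclic alkenes, the methyl esters and the inter-unit ester survive and the silyl esters hydrolyse on work-up.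

Compound list
1 | D-malic acid, (R)-2-hydroxybutanedioic acid | O[C@@H](C(=O)O)CC(=O)O | starting material
2 | O-trifluoroacetyl-D-malic anhydride | O=C1C[C@@H](OC(=O)C(F)(F)F)C(=O)O1 | intermediate
3 | (R)-malic acid 1-methyl ester, (3R)-3-hydroxy-4-methoxy-4-oxobutanoic acid | O[C@@H](C(=O)OC)CC(=O)O | intermediate
4 | 1-methyl 4-[2-(trimethylsilyl)ethyl] (R)-malate | O[C@@H](C(=O)OC)CC(=O)OCC[Si](C)(C)C | intermediate
5 | dilithio alkoxide enolate of 4 | [Li]O[C@@H](C(=O)OC)C=C(O[Li])OCC[Si](C)(C)C | intermediate
6 | isocitrate block A, 3-tert-butyl 1-methyl 2-[2-(trimethylsilyl)ethyl] (1R,2S)-1-hydroxypropane-1,2,3-tricarboxylate | O[C@@H](C(=O)OC)[C@H](CC(=O)OC(C)(C)C)C(=O)OCC[Si](C)(C)C | intermediate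
7 | dimethyl D-malate, dimethyl (R)-2-hydroxybutanedioate | O[C@@H](C(=O)OC)CC(=O)OC | starting material
8 | dilithio alkoxide enolate of 7 | [Li]O[C@@H](C(=O)OC)C=C(O[Li])OC | intermediate
9 | isocitrate block B, 3-tert-butyl 1,2-dimethyl (1R,2S)-1-hydroxypropane-1,2,3-tricarboxylate | O[C@@H](C(=O)OC)[C@H](CC(=O)OC(C)(C)C)C(=O)OC | intermediate
10 | (1S,3R)-(−)-camphoric acid, cis-1,2,2-trimethylcyclopentane-1,3-dicarboxylic acid | OC(=O)[C@@]1(C)CC[C@@H](C(=O)O)C1(C)C | starting material
11 | camphoric anhydride, (1S,5R)-1,8,8-trimethyl-3-oxabicyclo[3.2.1]octane-2,4-dione | O=C1OC(=O)[C@@]2(C)CC[C@@H]1C2(C)C | intermediate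
12 | Barton ester, (1S,3R)-1,2,2-trimethyl-3-{[(2-thioxopyridin-1(2H)-yl)oxy]carbonyl}cyclopentane-1-carboxylic acid | OC(=O)[C@@]1(C)CC[C@@H](C(=O)ON2C=CC=CC2=S)C1(C)C | intermediate
13 | (S)-camphonanic acid, (1S)-1,2,2-trimethylcyclopentane-1-carboxylic acid | OC(=O)[C@@]1(C)CCCC1(C)C | intermediate
14 | 1-[(1S)-1,2,2-trimethylcyclopentyl]ethan-1-one | CC(=O)[C@@]1(C)CCCC1(C)C | intermediate
15 | lithium enolate of 14 | C=C(O[Li])[C@@]1(C)CCCC1(C)C | intermediate
16 | 1-[(1S)-1,2,2-trimethylcyclopentyl]pent-4-yn-1-one | C#CCCC(=O)[C@@]1(C)CCCC1(C)C | intermediate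
17 | (1S)-1-[(1S)-1,2,2-trimethylcyclopentyl]pent-4-yn-1-ol | C#CCC[C@H](O)[C@@]1(C)CCCC1(C)C | intermediate
18 | dilithio alkoxide acetylide of 17 | [Li]C#CCC[C@H](O[Li])[C@@]1(C)CCCC1(C)C | intermediate
19 | (6S)-6-[(1S)-1,2,2-trimethylcyclopentyl]hex-2-yne-1,6-diol | OCC#CCC[C@H](O)[C@@]1(C)CCCC1(C)C | intermediate
20 | cyclic alkenylaluminate from 19 (five-membered O–C11–C9=C8–Al chelate, C5 alkoxide, idealised sodium salt) | COCCO[Al-]1(OCCOC)OCC=C1CC[C@H]([O-])[C@@]1(C)CCCC1(C)C.[Na+].[Na+] | intermediate
21 | (2Z,6S)-3-iodo-6-[(1S)-1,2,2-trimethylcyclopentyl]hex-2-ene-1,6-diol | OC/C=C(I)/CC[C@H](O)[C@@]1(C)CCCC1(C)C | intermediate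
22 | (1S,4Z)-6-bromo-4-iodo-1-[(1S)-1,2,2-trimethylcyclopentyl]hex-4-en-1-ol | BrC/C=C(I)/CC[C@H](O)[C@@]1(C)CCCC1(C)C | intermediate
23 | iodoalkenyl ether A, O-[(2Z,6S)-6-hydroxy-3-iodo-6-((1S)-1,2,2-trimethylcyclopentyl)hex-2-enyl] derivative of 6 | CC1(C)CCC[C@]1(C)[C@@H](O)CC/C(I)=C/CO[C@@H](C(=O)OC)[C@H](CC(=O)OC(C)(C)C)C(=O)OCC[Si](C)(C)C | intermediate
24 | allylsilane carbinol A, as 23 with CH2SiMe3 in place of iodine (2Z) | CC1(C)CCC[C@]1(C)[C@@H](O)CC/C(C[Si](C)(C)C)=C/CO[C@@H](C(=O)OC)[C@H](CC(=O)OC(C)(C)C)C(=O)OCC[Si](C)(C)C | intermediate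
25 | allylsilane mesylate A, (5S)-methanesulfonate of 24 | CC1(C)CCC[C@]1(C)[C@@H](OS(C)(=O)=O)CC/C(C[Si](C)(C)C)=C/CO[C@@H](C(=O)OC)[C@H](CC(=O)OC(C)(C)C)C(=O)OCC[Si](C)(C)C | intermediate
26 | ring-enlarged C10 cation (2,2,6-trimethylcyclohexyl cation with the (5R) side chain, mesylate counter-ion) | C[C+]1CCCC(C)(C)[C@@H]1CC/C(C[Si](C)(C)C)=C/CO[C@@H](C(=O)OC)[C@H](CC(=O)OC(C)(C)C)C(=O)OCC[Si](C)(C)C.CS(=O)(=O)[O-] | intermediate
27 | albicanyl ether A, O-[(5S,9S,10S)-drim-8(12)-en-11-yl] derivative of 6 | C=C1CC[C@H]2C(C)(C)CCC[C@]2(C)[C@H]1CO[C@@H](C(=O)OC)[C@H](CC(=O)OC(C)(C)C)C(=O)OCC[Si](C)(C)C | intermediate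
28 | acid A, as 27 with free central carboxyl | C=C1CC[C@H]2C(C)(C)CCC[C@]2(C)[C@H]1CO[C@@H](C(=O)OC)[C@H](CC(=O)OC(C)(C)C)C(=O)O | intermediate
29 | geranyl bromide, (2E)-1-bromo-3,7-dimethylocta-2,6-diene | CC(C)=CCC/C(C)=C/CBr | starting material
30 | lithium (5E)-6,10-dimethylundeca-5,9-dien-1-ynide | [Li]C#CCC/C=C(\C)CCC=C(C)C | intermediate
31 | (6E)-7,11-dimethyldodeca-6,10-dien-2-yn-1-ol | CC(C)=CCC/C(C)=C/CCC#CCO | intermediate
32 | cyclic alkenylaluminate from 31 (idealised sodium salt) | COCCO[Al-]1(OCCOC)OCC=C1CC/C=C(\C)CCC=C(C)C.[Na+] | intermediate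
33 | (2Z,6E)-3-iodo-7,11-dimethyldodeca-2,6,10-trien-1-ol | CC(C)=CCC/C(C)=C/CC/C(I)=C/CO | intermediate
34 | (2Z,6E)-1-bromo-3-iodo-7,11-dimethyldodeca-2,6,10-triene | CC(C)=CCC/C(C)=C/CC/C(I)=C/CBr | intermediate
35 | iodotrienyl ether B, O-[(2Z,6E)-3-iodo-7,11-dimethyldodeca-2,6,10-trienyl] derivative of 9 | CC(C)=CCC/C(C)=C/CC/C(I)=C/CO[C@@H](C(=O)OC)[C@H](CC(=O)OC(C)(C)C)C(=O)OC | intermediate
36 | 12-hydroxy iodotrienyl ether B (2Z,6E,10E) | OC/C(C)=C/CC/C(C)=C/CC/C(I)=C/CO[C@@H](C(=O)OC)[C@H](CC(=O)OC(C)(C)C)C(=O)OC | intermediate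
37 | allylsilane allylic alcohol B, as 36 with CH2SiMe3 in place of iodine | OC/C(C)=C/CC/C(C)=C/CC/C(C[Si](C)(C)C)=C/CO[C@@H](C(=O)OC)[C@H](CC(=O)OC(C)(C)C)C(=O)OC | intermediate
38 | epoxy alcohol B, (10S,11S)-10,11-epoxide of 37 (drimane C3 and C4 both S) | OC[C@]1(C)O[C@H]1CC/C(C)=C/CC/C(C[Si](C)(C)C)=C/CO[C@@H](C(=O)OC)[C@H](CC(=O)OC(C)(C)C)C(=O)OC | intermediate
39 | silyl-protected epoxide B, tert-butyldiphenylsilyl ether of 38 | CC(C)(C)[Si](OC[C@]1(C)O[C@H]1CC/C(C)=C/CC/C(C[Si](C)(C)C)=C/CO[C@@H](C(=O)OC)[C@H](CC(=O)OC(C)(C)C)C(=O)OC)(c1ccccc1)c1ccccc1 | intermediate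
40 | 3β-hydroxy bicycle B, O-[3β-hydroxy-13-(tert-butyldiphenylsilyloxy)drim-8(12)-en-11-yl] derivative of 9 (4α-CH2OSi, 4β-CH3, 5α-H, 9α-H, 10β-CH3) | CC(C)(C)[Si](OC[C@]1(C)[C@@H](O)CC[C@]2(C)[C@@H](CO[C@@H](C(=O)OC)[C@H](CC(=O)OC(C)(C)C)C(=O)OC)C(=C)CC[C@@H]12)(c1ccccc1)c1ccccc1 | intermediate
41 | 3-O-(imidazol-1-ylthiocarbonyl) bicycle B | CC(C)(C)[Si](OC[C@]1(C)[C@@H](OC(=S)n3ccnc3)CC[C@]2(C)[C@@H](CO[C@@H](C(=O)OC)[C@H](CC(=O)OC(C)(C)C)C(=O)OC)C(=C)CC[C@@H]12)(c1ccccc1)c1ccccc1 | intermediate
42 | 13-silyloxyalbicanyl ether B (C3 deoxygenated) | CC(C)(C)[Si](OC[C@]1(C)CCC[C@]2(C)[C@@H](CO[C@@H](C(=O)OC)[C@H](CC(=O)OC(C)(C)C)C(=O)OC)C(=C)CC[C@@H]12)(c1ccccc1)c1ccccc1 | intermediate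
43 | alcohol B, O-[(4R,5R,9S,10S)-13-hydroxydrim-8(12)-en-11-yl] derivative of 9 | OC[C@]1(C)CCC[C@]2(C)[C@@H](CO[C@@H](C(=O)OC)[C@H](CC(=O)OC(C)(C)C)C(=O)OC)C(=C)CC[C@@H]12 | intermediate
44 | di-tert-butyl ester of the target | C=C1CC[C@H]2C(C)(C)CCC[C@]2(C)[C@H]1CO[C@@H](C(=O)OC)[C@H](CC(=O)OC(C)(C)C)C(=O)OC[C@]1(C)CCC[C@]2(C)[C@@H](CO[C@@H](C(=O)OC)[C@H](CC(=O)OC(C)(C)C)C(=O)OC)C(=C)CC[C@@H]12 | intermediate
45 | bis(trimethylsilyl) ester of the target | C=C1CC[C@H]2C(C)(C)CCC[C@]2(C)[C@H]1CO[C@@H](C(=O)OC)[C@H](CC(=O)O[Si](C)(C)C)C(=O)OC[C@]1(C)CCC[C@]2(C)[C@@H](CO[C@@H](C(=O)OC)[C@H](CC(=O)O[Si](C)(C)C)C(=O)OC)C(=C)CC[C@@H]12 | intermediate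
46 | CNP0139922.2 | C=C1CC[C@H]2C(C)(C)CCC[C@]2(C)[C@H]1CO[C@@H](C(=O)OC)[C@H](CC(=O)O)C(=O)OC[C@]1(C)CCC[C@]2(C)[C@@H](CO[C@@H](C(=O)OC)[C@H](CC(=O)O)C(=O)OC)C(=C)CC[C@@H]12 | target

Total step count: 30. Longest linear sequence: 14 steps (steps 5–16, then 29 and 30; the line 17–28, then 29 and 30, is equally long).

Steps most likely to fail

1. Step 15. Possible failures are migration of the methyl group or of C1 instead of C4, proton loss or hydride shift at the C10 cation before ring B closes, and closure to the cis-decalin. The fallback separates the shift and the ring closure into two known operations.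
 - It sets out from 23. Mesylation (MsCl, Et3N, CH2Cl2, −30 °C) gives the iodoalkenyl mesylate F1.
 - The electron-poor iodoalkene cannot intercept a cation. Buffered solvolysis in aqueous acetone (CaCO3, 50 °C), the classical cyclopentylcarbinyl-to-cyclohexyl ring enlargement with capture by water, should therefore give the ring-enlarged tertiary alcohol F2.
 - Negishi coupling under the conditions of step 13 gives the allylsilane tertiary alcohol F3.
 - Ionisation of the tertiary carbinol (Sc(OTf)3 cat, (CF3)2CHOH–CH2Cl2, 0 °C), a known tertiary-carbinol-initiated allylsilane cyclisation, closes ring B through the equatorial-chain chair and comes back to the route at 27.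

2. Step 25. Possible failures are rearrangement of the inductively deactivated epoxide to a carbonyl compound, five-membered closure at C3, sequestration of the Lewis acid by the three esters, and loss of the tert-butyl ester. The fallback changes from the cationic to the radical manifold and needs no allylsilane.
 - It sets out from 9. Ag2O-mediated alkylation with commercial (2E,6E)-farnesyl bromide gives the farnesyl ether F4.
 - SeO2/t-BuOOH gives the 12-hydroxyfarnesyl ether F5.
 - Sharpless epoxidation with L-(+)-diethyl tartrate gives the epoxy alcohol F6.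
 - Silylation gives the silyl-protected epoxyfarnesyl ether F7.
 - Titanocene monochloride (trivalent titanium, Cp2TiCl from Cp2TiCl2 and Mn, THF, rt) opens the epoxide homolytically. The C4 radical closes both rings through the chair–chair array and the C8 radical is converted into the exocyclic alkene by β-hydrogen loss, which comes back to the route at 40.
 - In this variant the equatorial placement of the larger CH2OSi group at the planar C4 radical rests on steric preference only.

3. Step 12 (the same holds for step 20). Possible failures are sluggish O-alkylation of the hindered secondary hydroxy ester, lactonisation of the hydroxy triester, and hydrolysis of the allylic bromide on the silver surface. The fallback activates the allylic alcohol as an imidate under acid catalysis instead of a halide under silver assistance.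
 - It sets out from 21. Cl3CCN with DBU (cat) at 0 °C takes the primary allylic hydroxyl and gives the allylic trichloroacetimidate F8.
 - F8 alkylates 6 under TfOH catalysis (cyclohexane–CH2Cl2, 0 °C) and comes back to the route at 23.

Further compounds
F1 | step 15 | iodoalkenyl mesylate, (5S)-methanesulfonate of 23 | CC1(C)CCC[C@]1(C)[C@@H](OS(C)(=O)=O)CC/C(I)=C/CO[C@@H](C(=O)OC)[C@H](CC(=O)OC(C)(C)C)C(=O)OCC[Si](C)(C)C
F2 | step 15 | ring-enlarged tertiary alcohol (C10 hydroxyl anti to C4, iodoalkene side chain on (5S)-C5) | C[C@]1(O)CCCC(C)(C)[C@@H]1CC/C(I)=C/CO[C@@H](C(=O)OC)[C@H](CC(=O)OC(C)(C)C)C(=O)OCC[Si](C)(C)C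
F3 | step 15 | allylsilane tertiary alcohol, as F2 with CH2SiMe3 in place of iodine | C[C@]1(O)CCCC(C)(C)[C@@H]1CC/C(C[Si](C)(C)C)=C/CO[C@@H](C(=O)OC)[C@H](CC(=O)OC(C)(C)C)C(=O)OCC[Si](C)(C)C
F4 | step 25 | farnesyl ether, O-[(2E,6E)-farnesyl] derivative of 9 | CC(C)=CCC/C(C)=C/CC/C(C)=C/CO[C@@H](C(=O)OC)[C@H](CC(=O)OC(C)(C)C)C(=O)OC
F5 | step 25 | 12-hydroxyfarnesyl ether (2E,6E,10E) | OC/C(C)=C/CC/C(C)=C/CC/C(C)=C/CO[C@@H](C(=O)OC)[C@H](CC(=O)OC(C)(C)C)C(=O)OC
F6 | step 25 | epoxy alcohol, (10S,11S)-10,11-epoxide of F5 | OC[C@]1(C)O[C@H]1CC/C(C)=C/CC/C(C)=C/CO[C@@H](C(=O)OC)[C@H](CC(=O)OC(C)(C)C)C(=O)OC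
F7 | step 25 | silyl-protected epoxyfarnesyl ether, tert-butyldiphenylsilyl ether of F6 | CC(C)(C)[Si](OC[C@]1(C)O[C@H]1CC/C(C)=C/CC/C(C)=C/CO[C@@H](C(=O)OC)[C@H](CC(=O)OC(C)(C)C)C(=O)OC)(c1ccccc1)c1ccccc1
F8 | step 12 | allylic trichloroacetimidate of 21 (primary hydroxyl) | N=C(OC/C=C(I)/CC[C@H](O)[C@@]1(C)CCCC1(C)C)C(Cl)(Cl)Cl
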